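**Retrosynthetic overview**
- The target is cut at the ester C–O bond (to (R)-2-methylbutanoic acid) and at the aryl–O bond (to 7-bromocoumarin), leaving a cis diol, (1R,5S)-5-(hydroxymethyl)-4,6,6-trimethylcyclohex-3-en-1-ol.
- Key C–C disconnection: the ring–CH2OH bond. It is made by a hydroxymethyl anion (an α-alkoxymethyllithium, a formyl anion at the alcohol oxidation level) delivered in a Wittig–Still [2,3] shift from the allylic oxygen of a cis-cyclohex-4-ene-1,3-diol. This one step sets the ring stereocentre next to the quaternary carbon and fixes the alkene position.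
- The cis-1,3-diol comes from Luche reduction of an (R)-5-hydroxy enone, made by copper-catalysed asymmetric β-borylation/oxidation of 2,4,4-trimethylcyclohexa-2,5-dienone (one dehydrogenation from the commercial enone).
- Rings: none is built. The carbocycle comes from the cyclohexenone and the coumarin from 7-bromocoumarin.

Assumption: the four building blocks (the trimethylcyclohexenone, the stannylmethyl iodide, 7-bromocoumarin and (R)-2-methylbutanoic acid) are purchased, and the ligand enantiomer named in step 2 is taken to give the 5R boronate; if the first run shows the opposite sense, its mirror image is used.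

**Step 1**
Reactants: 1 2,4,4-trimethylcyclohex-2-en-1-one
Product: 2 2,4,4-trimethylcyclohexa-2,5-dien-1-one
Conditions: DDQ (1.5 equiv), TsOH·H2O (10 mol%), 1,4-dioxane, 100 °C
Reagents that add atoms: none
Why: DDQ dehydrogenation of the enol can only remove hydrogen from C5–C6 (C4 is quaternary), giving the cross-conjugated dienone without creating a stereocentre.

**Step 2**
Reactants: 2 2,4,4-trimethylcyclohexa-2,5-dien-1-one
Product: 4 (5R)-5-hydroxy-2,4,4-trimethylcyclohex-2-en-1-one, via pinacol boronate 3 (not isolated)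
Conditions: CuCl (5 mol%), NaOtBu (10 mol%), (R)-1-[(Sp)-2-(diphenylphosphino)ferrocenyl]ethyldicyclohexylphosphine (Josiphos, C36H44FeP2, 6 mol%), B2pin2 (1.1 equiv), MeOH (2 equiv), THF, 0 °C to rt; then NaBO3·4H2O, THF/H2O, rt
Reagents that add atoms: bis(pinacolato)diboron, CC1(C)OB(OC1(C)C)B1OC(C)(C)C(C)(C)O1 (boron of 3); sodium perborate, [Na+].[Na+].O[B-]1(O)OO[B-](O)(O)OO1 (hydroxyl oxygen of 4)
Why: Copper-catalysed asymmetric conjugate borylation adds the ligand-bound Cu–Bpin to the α-unsubstituted enone arm (more electrophilic and less hindered than the α-methyl arm), the chiral diphosphine choosing the face so that C5 is R, and perborate oxidation of the C–B bond then proceeds with retention.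

**Step 3**
Reactants: 4 (5R)-5-hydroxy-2,4,4-trimethylcyclohex-2-en-1-one
Product: 5 (1R,3S)-4,6,6-trimethylcyclohex-4-ene-1,3-diol (the two hydroxyls cis)
Conditions: NaBH4, CeCl3·7H2O, MeOH, −78 °C
Reagents that add atoms: none
Why: Luche 1,2-reduction, in which hydride adds axially to the half-chair with the C5 oxygen equatorial (the face opposite the C5–O bond), so the new allylic carbinol (S) is cis to the existing one; any trans isomer is removed by chromatography.

**Step 4**
Reactants: 5 (1R,3S)-4,6,6-trimethylcyclohex-4-ene-1,3-diol; 6 tributyl(iodomethyl)stannane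
Product: 7 (1R,5S)-2,2,4-trimethyl-5-[(tributylstannyl)methoxy]cyclohex-3-en-1-ol
Conditions: KH (1.05 equiv), THF, 0 °C; then 6 (1.05 equiv), 0 °C to rt
Reagents that add atoms: none
Why: Williamson etherification, in which the allylic alkoxide reacts faster than the alkoxide next to the quaternary carbon (neopentylic), so the stannylmethyl group goes onto the allylic oxygen and neither stereocentre is touched.

**Step 5**
Reactants: 7 (1R,5S)-2,2,4-trimethyl-5-[(tributylstannyl)methoxy]cyclohex-3-en-1-ol
Product: 9 (1R,5S)-5-(hydroxymethyl)-4,6,6-trimethylcyclohex-3-en-1-ol, via dilithiated α-alkoxymethyl carbanion 8 (not isolated)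
Conditions: n-BuLi (2.2 equiv), THF, −78 to −20 °C; then H2O
Reagents that add atoms: n-butyllithium, CCCC[Li] (lithium of 8 only; nothing but hydrogen stays in 9)
Why: Wittig–Still [2,3]-sigmatropic rearrangement, in which tin–lithium exchange makes the O–CH2 carbon a carbanion (a hydroxymethyl anion, so an oxygen-bearing carbon attacks the electrophilic terminus of an allylic ether) that is delivered suprafacially, breaking the allylic C–O bond, moving the double bond to the trisubstituted position and forming the new C–C bond on the face the oxygen occupied, hence cis to the ring hydroxyl (5S).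

**Step 6**
Reactants: 9 (1R,5S)-5-(hydroxymethyl)-4,6,6-trimethylcyclohex-3-en-1-ol; 10 7-bromo-2H-chromen-2-one (7-bromocoumarin, 1.2 equiv)
Product: 11 7-{[(1S,5R)-5-hydroxy-2,6,6-trimethylcyclohex-2-en-1-yl]methoxy}-2H-chromen-2-one
Conditions: [Pd(allyl)Cl]2 (2.5 mol%), RockPhos [2-(di-tert-butylphosphino)-3-methoxy-6-methyl-2′,4′,6′-triisopropylbiphenyl] (7.5 mol%), Cs2CO3 (1.5 equiv), toluene, 80 °C
Reagents that add atoms: none
Why: Palladium-catalysed C–O cross-coupling (Buchwald–Hartwig etherification), in which the primary alcohol couples far faster than the neopentylic secondary one and, because the alcohol is the nucleophile, the CH2–O carbon is never activated, so the cis-1,4-diol cannot close to a bridged tetrahydrofuran as it would under Mitsunobu or sulfonate activation; no stereocentre is touched.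

**Step 7**
Reactants: 11 7-{[(1S,5R)-5-hydroxy-2,6,6-trimethylcyclohex-2-en-1-yl]methoxy}-2H-chromen-2-one; 12 (2R)-2-methylbutanoic acid (1.5 equiv)
Product: 13 (1R,5S)-4,6,6-trimethyl-5-{[(2-oxo-2H-chromen-7-yl)oxy]methyl}cyclohex-3-en-1-yl (2R)-2-methylbutanoate
Conditions: DCC (1.6 equiv), DMAP (0.3 equiv), CH2Cl2, 0 °C to rt
Reagents that add atoms: none
Why: Steglich esterification acylates the hindered secondary alcohol on oxygen, so the ring carbinol keeps its R configuration and the α-stereocentre of the acid is not enolised under these neutral, low-temperature conditions.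

**Compound list**
1 | 2,4,4-trimethylcyclohex-2-en-1-one | CC1=CC(C)(C)CCC1=O | starting material
2 | 2,4,4-trimethylcyclohexa-2,5-dien-1-one | CC1=CC(C)(C)C=CC1=O | intermediate
3 | (5R)-2,4,4-trimethyl-5-(4,4,5,5-tetramethyl-1,3,2-dioxaborolan-2-yl)cyclohex-2-en-1-one | CC1(C)OB(OC1(C)C)[C@@H]1CC(=O)C(C)=CC1(C)C | intermediate
4 | (5R)-5-hydroxy-2,4,4-trimethylcyclohex-2-en-1-one | O[C@@H]1CC(=O)C(C)=CC1(C)C | intermediate
5 | (1R,3S)-4,6,6-trimethylcyclohex-4-ene-1,3-diol (cis diol) | O[C@@H]1C[C@H](O)C(C)=CC1(C)C | intermediate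
6 | tributyl(iodomethyl)stannane | CCCC[Sn](CCCC)(CCCC)CI | starting material
7 | (1R,5S)-2,2,4-trimethyl-5-[(tributylstannyl)methoxy]cyclohex-3-en-1-ol | O[C@@H]1C[C@H](OC[Sn](CCCC)(CCCC)CCCC)C(C)=CC1(C)C | intermediate
8 | lithium (1R,5S)-5-(lithiomethoxy)-2,2,4-trimethylcyclohex-3-en-1-olate | [Li]O[C@@H]1C[C@H](OC[Li])C(C)=CC1(C)C | intermediate
9 | (1R,5S)-5-(hydroxymethyl)-4,6,6-trimethylcyclohex-3-en-1-ol (OH and CH2OH cis) | O[C@@H]1CC=C(C)[C@H](CO)C1(C)C | intermediate
10 | 7-bromo-2H-chromen-2-one | O=c1ccc2ccc(Br)cc2o1 | starting material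
11 | 7-{[(1S,5R)-5-hydroxy-2,6,6-trimethylcyclohex-2-en-1-yl]methoxy}-2H-chromen-2-one | O[C@@H]1CC=C(C)[C@H](COc2ccc3ccc(=O)oc3c2)C1(C)C | intermediate
12 | (2R)-2-methylbutanoic acid | CC[C@@H](C)C(=O)O | starting material
13 | (1R,5S)-4,6,6-trimethyl-5-{[(2-oxo-2H-chromen-7-yl)oxy]methyl}cyclohex-3-en-1-yl (2R)-2-methylbutanoate | CC[C@@H](C)C(=O)O[C@@H]1CC=C(C)[C@H](COc2ccc3ccc(=O)oc3c2)C1(C)C | target

Total steps: 7. Longest linear sequence: 7 steps (1 to 13).

**Steps most likely to fail**

The rearrangement in step 5 is the most exposed. The new bond forms next to a quaternary carbon, and a [1,2] shift or simple protonation of the carbanion to a methyl ether can compete. The fallback sets out from 5 and drops the organolithium altogether. Heating 5 with N,N-dimethylformamide dimethyl acetal in xylene at 150 °C turns the allylic oxygen into a formamide acetal, which loses methanol to an alkoxy(dimethylamino)carbene (a carbamoyl anion equivalent). This undergoes the same suprafacial [2,3] shift (Büchi rearrangement) to the amide (1S,5R)-5-hydroxy-N,N,2,6,6-pentamethylcyclohex-2-ene-1-carboxamide F2. Reduction of F2 with LiNH2BH3 in THF gives the primary alcohol, and the route is rejoined at 9.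

The etherification in step 6 may stall with this β-branched alcohol or damage the coumarin lactone under carbonate at 80 °C. The fallback sets out from 9 and makes the ether by Mitsunobu chemistry only after the ring hydroxyl has been acylated, so that it cannot cyclise onto the activated CH2. TBSCl and imidazole silylate the primary hydroxyl only, giving (1R,5S)-5-{[(tert-butyldimethylsilyl)oxy]methyl}-4,6,6-trimethylcyclohex-3-en-1-ol F3. Steglich esterification with 12 gives (1R,5S)-5-{[(tert-butyldimethylsilyl)oxy]methyl}-4,6,6-trimethylcyclohex-3-en-1-yl (2R)-2-methylbutanoate F4. HF·pyridine removes the silyl group to give (1R,5S)-5-(hydroxymethyl)-4,6,6-trimethylcyclohex-3-en-1-yl (2R)-2-methylbutanoate F5. Mitsunobu coupling of F5 with umbelliferone (7-hydroxycoumarin; PPh3, DIAD, THF) then rejoins the route at 13.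

The borylation in step 2 may give too low an enantiomeric excess, or attack the wrong arm of the dienone. The fallback sets out from 2 and introduces the oxygen as an epoxide. Aqueous H2O2 with a cinchona-derived primary amine salt (iminium catalysis; quinine or quinidine series, whichever gives the S,S epoxide) epoxidises the less substituted double bond to (1S,6S)-3,5,5-trimethyl-7-oxabicyclo[4.1.0]hept-3-en-2-one F1. Reductive cleavage of the Cα–O bond of F1 with (PhSe)2, NaBH4 and AcOH in EtOH at 0 °C gives the β-hydroxy ketone, and the route is rejoined at 4.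

**Further compounds**
F1 | step 2 | (1S,6S)-3,5,5-trimethyl-7-oxabicyclo[4.1.0]hept-3-en-2-one | CC1=CC(C)(C)[C@@H]2O[C@@H]2C1=O
F2 | step 5 | (1S,5R)-5-hydroxy-N,N,2,6,6-pentamethylcyclohex-2-ene-1-carboxamide | O[C@@H]1CC=C(C)[C@H](C(=O)N(C)C)C1(C)C
F3 | step 6 | (1R,5S)-5-{[(tert-butyldimethylsilyl)oxy]methyl}-4,6,6-trimethylcyclohex-3-en-1-ol | O[C@@H]1CC=C(C)[C@H](CO[Si](C)(C)C(C)(C)C)C1(C)C
F4 | step 6 | (1R,5S)-5-{[(tert-butyldimethylsilyl)oxy]methyl}-4,6,6-trimethylcyclohex-3-en-1-yl (2R)-2-methylbutanoate | CC[C@@H](C)C(=O)O[C@@H]1CC=C(C)[C@H](CO[Si](C)(C)C(C)(C)C)C1(C)C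
F5 | step 6 | (1R,5S)-5-(hydroxymethyl)-4,6,6-trimethylcyclohex-3-en-1-yl (2R)-2-methylbutanoate | CC[C@@H](C)C(=O)O[C@@H]1CC=C(C)[C@H](CO)C1(C)C
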